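**Plan**

- Retrosynthetic cuts: first C7'–C8' (ring B C10 unit + C30 retro-polyenyl triflate), then C7=C8 (ring A C10 sulfone + C20 crocetindial). Both ring units come from ketoisophorone by one-carbon homologation at the shielded C6/C6' carbonyl.
- Forward: ring A sulfone and crocetindial give a C30 aldehyde (Julia–Kocienski). Remote enolisation with O-triflation then moves all chain double bonds into the retro positions and turns C8' into an alkenyl triflate (fragment 2).
- Key event: palladium-carbene coupling of the ring B aldehyde tosylhydrazone (fragment 1) with fragment 2. It is possible because ring B ends in the exocyclic C6'=C7' alkene: ring carbon C6', between quaternary C1' and the C4'=C5' alkene, can carry the one hydrogen that palladium removes after C7' has bonded to C8'. C7' and C8' are both former formyl carbons; C7' is polarity-reversed as a carbene.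
- Stereochemistry: C3' (S) from Ru-catalysed asymmetric transfer hydrogenation of ketoisophorone. The C6/C6' epimers, the 7-alkene isomers and the hydrazone isomers all converge. Chain E geometry comes from the s-trans polyenal; 6E and 6'E are expected from the transoid preference in enolisation and in β-hydride elimination.
- End game: ketal hydrolysis, then desilylation.

Key step: step 14

Remark: carotenoid numbering is used; ring A is the keto ring (C1–C6), ring B the hydroxy ring (C1'–C6'). Ketoisophorone and crocetindial are taken as commercial.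
Assumption: the Ru–TsDPEN catalyst shows on the ene-dione the facial preference it shows on aryl and alkenyl ketones; if the (R)-alcohol forms, the (R,R)-catalyst is used instead.

**Route**

Step 1
Reactants: 1 ketoisophorone (2,6,6-trimethylcyclohex-2-ene-1,4-dione)
Product: 2 (4S)-4-hydroxy-2,6,6-trimethylcyclohex-2-en-1-one
Conditions: RuCl[(S,S)-TsDPEN](p-cymene) (cat.), i-PrOH, rt
Reagents that add atoms: none
Why: Noyori asymmetric transfer hydrogenation should reduce only the less hindered C4 carbonyl (C1 is shielded by the gem-dimethyl carbon and the C2 methyl), and the chiral Ru hydride delivers hydrogen to one carbonyl face to set the (S)-carbinol that becomes C3' of the target.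

Step 2
Reactants: 2 (4S)-4-hydroxy-2,6,6-trimethylcyclohex-2-en-1-one
Product: 3 (4S)-4-[tert-butyl(dimethyl)silyl]oxy-2,6,6-trimethylcyclohex-2-en-1-one
Conditions: TBSCl, imidazole, DMF, rt
Reagents that add atoms: tert-butyldimethylsilyl chloride, CC(C)(C)[Si](C)(C)Cl
Why: Standard imidazole-promoted silylation of a secondary allylic alcohol gives a silyl ether that tolerates the basic, oxidative and organometallic steps that follow and does not touch the stereocentre.

Step 3
Reactants: 3 (4S)-4-[tert-butyl(dimethyl)silyl]oxy-2,6,6-trimethylcyclohex-2-en-1-one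
Product: 4 tert-butyl(dimethyl){[(1S)-3,5,5-trimethyl-4-methylidenecyclohex-2-en-1-yl]oxy}silane
Conditions: Cp2TiMe2 (2.5 equiv), toluene, 70 °C, dark
Reagents that add atoms: dimethyltitanocene, [CH3-].[CH3-].[Ti+4].c1cc[cH-]c1.c1cc[cH-]c1
Why: Petasis methylenation uses the small, non-basic titanium methylidene Cp2Ti=CH2, which should olefinate the shielded enone carbonyl without γ-enolisation, so the silyloxy stereocentre is not epimerised.

Step 4
Reactants: 4 tert-butyl(dimethyl){[(1S)-3,5,5-trimethyl-4-methylidenecyclohex-2-en-1-yl]oxy}silane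
Product: 6 {(1RS,4S)-4-[tert-butyl(dimethyl)silyl]oxy-2,6,6-trimethylcyclohex-2-en-1-yl}methanol, via alkylborane 5 (not isolated)
Conditions: 9-BBN, THF, 0 °C → rt; then NaOH, H2O2, 0 °C
Reagents that add atoms: hydrogen peroxide, OO
Why: Anti-Markovnikov hydroboration–oxidation places boron only on the unhindered terminal CH2 and leaves the trisubstituted ring alkene alone; the new ring stereocentre forms as a mixture, which is harmless because step 14 erases it.

Step 5
Reactants: 6 {(1RS,4S)-4-[tert-butyl(dimethyl)silyl]oxy-2,6,6-trimethylcyclohex-2-en-1-yl}methanol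
Product: 7 (1RS,4S)-4-[tert-butyl(dimethyl)silyl]oxy-2,6,6-trimethylcyclohex-2-ene-1-carbaldehyde
Conditions: Dess–Martin periodinane, NaHCO3, CH2Cl2, 0 °C
Reagents that add atoms: none
Why: Buffered Dess–Martin oxidation converts the primary alcohol into the β,γ-unsaturated aldehyde under near-neutral conditions that should not move the ring double bond into conjugation.

Step 6
Reactants: 7 (1RS,4S)-4-[tert-butyl(dimethyl)silyl]oxy-2,6,6-trimethylcyclohex-2-ene-1-carbaldehyde
Product: 8 N'-({(1RS,4S)-4-[tert-butyl(dimethyl)silyl]oxy-2,6,6-trimethylcyclohex-2-en-1-yl}methylidene)-4-methylbenzenesulfonohydrazide (fragment 1)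
Conditions: TsNHNH2, MeOH, rt
Reagents that add atoms: p-toluenesulfonyl hydrazide, Cc1ccc(cc1)S(=O)(=O)NN
Why: Condensation of an aldehyde with tosylhydrazide gives the N-tosylhydrazone without added acid; its C=N isomers and C1 epimers need no separation because all of them converge in step 14.

Step 7
Reactants: 1 ketoisophorone (2,6,6-trimethylcyclohex-2-ene-1,4-dione)
Product: 9 7,9,9-trimethyl-1,4-dioxaspiro[4.5]dec-6-en-8-one
Conditions: HOCH2CH2OH, p-TsOH (cat.), benzene, reflux, Dean–Stark
Reagents that add atoms: ethylene glycol, OCCO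
Why: Acid-catalysed ketalisation should protect only the accessible C4 carbonyl, because the C1 carbonyl is flanked by the quaternary carbon and the methyl-bearing alkene carbon.

Step 8
Reactants: 9 7,9,9-trimethyl-1,4-dioxaspiro[4.5]dec-6-en-8-one
Product: 10 7,9,9-trimethyl-8-methylidene-1,4-dioxaspiro[4.5]dec-6-ene
Conditions: Cp2TiMe2 (2.5 equiv), toluene, 70 °C, dark
Reagents that add atoms: dimethyltitanocene, [CH3-].[CH3-].[Ti+4].c1cc[cH-]c1.c1cc[cH-]c1
Why: Petasis methylenation of the shielded ketone as in step 3; the reagent is neither acidic nor basic, so the allylic ketal survives.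

Step 9
Reactants: 10 7,9,9-trimethyl-8-methylidene-1,4-dioxaspiro[4.5]dec-6-ene
Product: 12 (7,9,9-trimethyl-1,4-dioxaspiro[4.5]dec-6-en-8-yl)methanol (racemic), via alkylborane 11 (not isolated)
Conditions: 9-BBN, THF, 0 °C → rt; then NaOH, H2O2, 0 °C
Reagents that add atoms: hydrogen peroxide, OO
Why: Regioselective hydroboration–oxidation of the terminal methylene as in step 4; the basic oxidative work-up keeps the ketal, and the new stereocentre is erased in step 13.

Step 10
Reactants: 12 (7,9,9-trimethyl-1,4-dioxaspiro[4.5]dec-6-en-8-yl)methanol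
Product: 13 1-phenyl-5-{[(7,9,9-trimethyl-1,4-dioxaspiro[4.5]dec-6-en-8-yl)methyl]sulfanyl}-1H-tetrazole
Conditions: PPh3, i-PrO2CN=NCO2i-Pr, 1-phenyl-1H-tetrazole-5-thiol, THF, 0 °C → rt
Reagents that add atoms: 1-phenyl-1H-tetrazole-5-thiol, SC1=NN=NN1c1ccccc1
Why: Mitsunobu thioetherification of a primary alcohol with the acidic tetrazole thiol proceeds under neutral conditions that the ketal tolerates.

Step 11
Reactants: 13 1-phenyl-5-{[(7,9,9-trimethyl-1,4-dioxaspiro[4.5]dec-6-en-8-yl)methyl]sulfanyl}-1H-tetrazole
Product: 14 1-phenyl-5-{[(7,9,9-trimethyl-1,4-dioxaspiro[4.5]dec-6-en-8-yl)methyl]sulfonyl}-1H-tetrazole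
Conditions: (NH4)6Mo7O24·4H2O (cat.), 30% H2O2, EtOH, 0 °C → rt
Reagents that add atoms: hydrogen peroxide, OO
Why: Molybdate-catalysed peroxide oxidation takes the sulfide to the sulfone chemoselectively, since an unactivated trisubstituted alkene is epoxidised far more slowly under these conditions.

Step 12
Reactants: 14 1-phenyl-5-{[(7,9,9-trimethyl-1,4-dioxaspiro[4.5]dec-6-en-8-yl)methyl]sulfonyl}-1H-tetrazole; 15 crocetindial ((2E,4E,6E,8E,10E,12E,14E)-2,6,11,15-tetramethylhexadeca-2,4,6,8,10,12,14-heptaenedial)
Product: 16 3,3-(ethylenedioxy)-8'-apo-ε-caroten-8'-al (racemic at C6, 7E/7Z mixture)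
Conditions: KN(SiMe3)2 (1.05 equiv) added to 14 and 15 (3 equiv), THF, −78 → 0 °C, dark
Reagents that add atoms: none
Why: Julia–Kocienski olefination under Barbier conditions with excess dialdehyde should favour mono-olefination at one formyl group (C7=C8 formed); the geometry of this alkene does not matter because step 13 turns it into the C7–C8 single bond.

Step 13
Reactants: 16 3,3-(ethylenedioxy)-8'-apo-ε-caroten-8'-al
Product: 18 C30 retro-polyenyl triflate (fragment 2): ring A with the C3 dioxolane, C4=C5 and exocyclic (6E)-C6=C7, all-E chain with double bonds 8=9, 10=11, 12=13, 14=15, 15'=14', 13'=12', 11'=10', 9'=8' and OTf on C8', via potassium polyenolate 17 (not isolated)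
Conditions: KN(SiMe3)2 (1.0 equiv), THF, −78 → −30 °C; then PhNTf2, −78 → 0 °C, dark
Reagents that add atoms: N-phenylbis(trifluoromethanesulfonimide), O=S(=O)(N(c1ccccc1)S(=O)(=O)C(F)(F)F)C(F)(F)F
Why: Vinylogous enolisation followed by O-sulfonylation (the long-range version of dienyl triflate formation from enals and of C4 deprotonation of retinoids): removal of the doubly allylic C6–H gives the linear polyenolate in which every chain single bond has become a double bond, E because the polyenal is s-trans, with 6E expected from the transoid arrangement that keeps C8 out of the plane of the C5 methyl, and PhNTf2 traps the oxygen terminus as the C8' enol triflate.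

Step 14
Reactants: 18 C30 retro-polyenyl triflate (fragment 2); 8 ring B aldehyde N-tosylhydrazone (fragment 1)
Product: 20 (3'S)-3'-[tert-butyl(dimethyl)silyl]oxy-3,3-(ethylenedioxy)-4',5'-didehydro-4,5'-retro-β,β-carotene (all-E), via diazoalkane 19 (not isolated)
Conditions: Pd2(dba)3 (2.5 mol %), XPhos (10 mol %), LiOtBu (2.5 equiv), 8 (1.3 equiv), 1,4-dioxane, 70 °C, dark, argon
Reagents that add atoms: none
Why: LiOtBu converts 8 into diazoalkane 19 (Bamford–Stevens), zerovalent palladium inserts into the C8'–OTf bond of 18, the alkenylpalladium takes up 19 as a palladium carbene at C7', and 1,2-migration of the C8' alkenyl group to the carbene carbon forms the C7'–C8' bond and an η3-allylpalladium (C7'–C8'–C9'); syn β-hydride elimination of the tertiary, allylic C6'–H then creates the exocyclic C6'=C7' alkene and returns zerovalent palladium. The closest known reaction type is the Barluenga coupling of N-tosylhydrazones with alkenyl halides or sulfonates to give conjugated dienes, including α-branched aldehyde hydrazones that give exocyclic trisubstituted alkenes. No ring is closed and no stereocentre is created: the C6' stereocentre and the hydrazone geometry, both mixtures in 8, are erased, so all isomers of 8 converge on one diene. The union joins two former carbonyl carbons of like polarity, which is possible because C7' is polarity-reversed as the diazo and carbene carbon. The step needs β-hydride elimination at C6'–H and E geometry at C6'=C7' and C8'=C9': C6'–H is the only sp3 β-hydrogen at the C7'-bound palladium and its loss gives the fully conjugated retro-polyene (methyl hydrogens at C9' would give only a cross-conjugated isomer), while π–σ–π equilibration of the allylpalladium keeps the chain syn at C9' and lets C7' epimerise, so elimination should run through the less strained transition state that places C8' beside the gem-dimethyl carbon C1' and not in the plane of the C5' methyl.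

Step 15
Reactants: 20 (3'S)-3'-[tert-butyl(dimethyl)silyl]oxy-3,3-(ethylenedioxy)-4',5'-didehydro-4,5'-retro-β,β-carotene
Product: 21 (3'S)-3'-[tert-butyl(dimethyl)silyl]oxy-4',5'-didehydro-4,5'-retro-β,β-caroten-3-one (all-E)
Conditions: oxalic acid (cat.), THF/H2O, rt, dark
Reagents that add atoms: water, O
Why: Mild acid hydrolysis of an acetal: the C3 ketal is allylic to the whole polyene, so its oxocarbenium ion forms under very weak acid, under which the less basic, hindered allylic silyl ether at C3' should neither ionise nor epimerise.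

Step 16
Reactants: 21 (3'S)-3'-[tert-butyl(dimethyl)silyl]oxy-4',5'-didehydro-4,5'-retro-β,β-caroten-3-one
Product: 22 (3'S)-3'-hydroxy-4',5'-didehydro-4,5'-retro-β,β-caroten-3-one (all-E; CNP0279160.1)
Conditions: Bu4NF, AcOH, THF, 0 °C → rt, dark; crystallisation under argon
Reagents that add atoms: none
Why: Fluoride-mediated desilylation buffered with acetic acid cleaves the Si–O bond without breaking the C3'–O bond, so the (S) configuration is retained and the base-sensitive dienone is spared.

**Compound list**

1 | ketoisophorone (2,6,6-trimethylcyclohex-2-ene-1,4-dione) | CC1=CC(=O)CC(C)(C)C1=O | starting material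
2 | (4S)-4-hydroxy-2,6,6-trimethylcyclohex-2-en-1-one | CC1=C[C@@H](O)CC(C)(C)C1=O | intermediate
3 | (4S)-4-[tert-butyl(dimethyl)silyl]oxy-2,6,6-trimethylcyclohex-2-en-1-one | CC1=C[C@@H](O[Si](C)(C)C(C)(C)C)CC(C)(C)C1=O | intermediate
4 | tert-butyl(dimethyl){[(1S)-3,5,5-trimethyl-4-methylidenecyclohex-2-en-1-yl]oxy}silane | CC1=C[C@@H](O[Si](C)(C)C(C)(C)C)CC(C)(C)C1=C | intermediate
5 | 9-({(4S)-4-[tert-butyl(dimethyl)silyl]oxy-2,6,6-trimethylcyclohex-2-en-1-yl}methyl)-9-borabicyclo[3.3.1]nonane | CC1=C[C@@H](O[Si](C)(C)C(C)(C)C)CC(C)(C)C1CB1C2CCCC1CCC2 | intermediate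
6 | {(1RS,4S)-4-[tert-butyl(dimethyl)silyl]oxy-2,6,6-trimethylcyclohex-2-en-1-yl}methanol | CC1=C[C@@H](O[Si](C)(C)C(C)(C)C)CC(C)(C)C1CO | intermediate
7 | (1RS,4S)-4-[tert-butyl(dimethyl)silyl]oxy-2,6,6-trimethylcyclohex-2-ene-1-carbaldehyde | CC1=C[C@@H](O[Si](C)(C)C(C)(C)C)CC(C)(C)C1C=O | intermediate
8 | N-tosylhydrazone of 7 (fragment 1) | CC1=C[C@@H](O[Si](C)(C)C(C)(C)C)CC(C)(C)C1C=NNS(=O)(=O)c1ccc(C)cc1 | intermediate
9 | 7,9,9-trimethyl-1,4-dioxaspiro[4.5]dec-6-en-8-one | CC1=CC2(OCCO2)CC(C)(C)C1=O | intermediate
10 | 7,9,9-trimethyl-8-methylidene-1,4-dioxaspiro[4.5]dec-6-ene | CC1=CC2(OCCO2)CC(C)(C)C1=C | intermediate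
11 | 9-[(7,9,9-trimethyl-1,4-dioxaspiro[4.5]dec-6-en-8-yl)methyl]-9-borabicyclo[3.3.1]nonane | CC1=CC2(OCCO2)CC(C)(C)C1CB1C2CCCC1CCC2 | intermediate
12 | (7,9,9-trimethyl-1,4-dioxaspiro[4.5]dec-6-en-8-yl)methanol (racemic) | CC1=CC2(OCCO2)CC(C)(C)C1CO | intermediate
13 | 1-phenyl-5-{[(7,9,9-trimethyl-1,4-dioxaspiro[4.5]dec-6-en-8-yl)methyl]sulfanyl}-1H-tetrazole | CC1=CC2(OCCO2)CC(C)(C)C1CSC1=NN=NN1c1ccccc1 | intermediate
14 | 1-phenyl-5-{[(7,9,9-trimethyl-1,4-dioxaspiro[4.5]dec-6-en-8-yl)methyl]sulfonyl}-1H-tetrazole | CC1=CC2(OCCO2)CC(C)(C)C1CS(=O)(=O)C1=NN=NN1c1ccccc1 | intermediate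
15 | crocetindial (all-E 2,6,11,15-tetramethylhexadeca-2,4,6,8,10,12,14-heptaenedial) | O=C/C(C)=C/C=C/C(C)=C/C=C/C=C(C)/C=C/C=C(C)/C=O | starting material
16 | 3,3-(ethylenedioxy)-8'-apo-ε-caroten-8'-al (racemic at C6, 7E/7Z) | CC1=CC2(OCCO2)CC(C)(C)C1C=C/C(C)=C/C=C/C(C)=C/C=C/C=C(C)/C=C/C=C(C)/C=O | intermediate
17 | potassium polyenolate of 16 (retro pattern, O- on C8') | CC1=CC2(OCCO2)CC(C)(C)\C1=C/C=C(C)/C=C/C=C(C)/C=C/C=C/C(C)=C/C=C/C(C)=C/[O-].[K+] | intermediate
18 | C30 retro-polyenyl triflate (fragment 2) | CC1=CC2(OCCO2)CC(C)(C)\C1=C/C=C(C)/C=C/C=C(C)/C=C/C=C/C(C)=C/C=C/C(C)=C/OS(=O)(=O)C(F)(F)F | intermediate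
19 | tert-butyl{[(1S)-4-(diazomethyl)-3,5,5-trimethylcyclohex-2-en-1-yl]oxy}dimethylsilane | CC1=C[C@@H](O[Si](C)(C)C(C)(C)C)CC(C)(C)C1C=[N+]=[N-] | intermediate
20 | (3'S)-3'-[tert-butyl(dimethyl)silyl]oxy-3,3-(ethylenedioxy)-4',5'-didehydro-4,5'-retro-β,β-carotene | CC1=CC2(OCCO2)CC(C)(C)\C1=C/C=C(C)/C=C/C=C(C)/C=C/C=C/C(C)=C/C=C/C(C)=C/C=C1/C(C)=C[C@@H](O[Si](C)(C)C(C)(C)C)CC1(C)C | intermediate
21 | (3'S)-3'-[tert-butyl(dimethyl)silyl]oxy-4',5'-didehydro-4,5'-retro-β,β-caroten-3-one | CC1=CC(=O)CC(C)(C)\C1=C/C=C(C)/C=C/C=C(C)/C=C/C=C/C(C)=C/C=C/C(C)=C/C=C1/C(C)=C[C@@H](O[Si](C)(C)C(C)(C)C)CC1(C)C | intermediate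
22 | (3'S)-3'-hydroxy-4',5'-didehydro-4,5'-retro-β,β-caroten-3-one (all-E; CNP0279160.1) | CC1=CC(=O)CC(C)(C)\C1=C/C=C(C)/C=C/C=C(C)/C=C/C=C/C(C)=C/C=C/C(C)=C/C=C1/C(C)=C[C@@H](O)CC1(C)C | target

**Summary and risks**

Total step count: 16.
Longest linear sequence: 10 steps (steps 7 to 16, from ketoisophorone through ring A).

Steps most likely to fail:

1. Step 14. Palladium may migrate along the polyenyl allyl system and eliminate a methyl hydrogen, giving cross-conjugated isomers. π–σ–π isomerisation may give poor E/Z control at C6'=C7' or erode the chain geometry. The carbene may cyclopropanate the polyene, and heating may cause thermal isomerisation. Fallback (sets out from 7 and 18, returns at 20): a cross-coupling with preset geometry. Aldehyde 7 is enolised with KN(SiMe3)2 and trapped with PhNTf2 in THF at −78 °C to give the exocyclic (E)-dienyl triflate F1, freed from its Z isomer by chromatography. Triflate 18 is converted by Miyaura borylation (B2pin2, PdCl2(dppf), KOAc, dioxane, 50 °C) into the C30 alkenyl pinacol boronate F2. Suzuki–Miyaura coupling of F1 with F2 (Pd(PPh3)4, aqueous K3PO4, THF, rt, dark) gives 20.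

2. Step 13. Deprotonation may occur kinetically at the C9 or C13 methyl groups instead of C6–H. The extended enolate may open the dioxolane by β-elimination. Facial control at C6=C7 may be poor. Fallback (sets out from 16, returns at 21): the acidity is raised so that a weak base suffices. The ketal of 16 is hydrolysed first (oxalic acid, THF/H2O) to the keto aldehyde F3, whose C6–H is activated by both the ring enone and the polyenal. Soft enolisation with i-Pr2NEt and PhNTf2 in CH2Cl2 (−40 °C → rt) sulfonylates the aldehyde oxygen, as formyl ketones do, and gives the dienone triflate F4. Coupling of F4 with 8 under the conditions of step 14 gives 21 directly, and step 15 is no longer needed.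

3. Step 3 (the same holds for step 8). Methylenation of the doubly flanked carbonyl may be slow, so that the titanium reagent decomposes thermally before conversion is complete. Fallback (sets out from 3, returns at 4): Peterson olefination. Addition of Me3SiCH2Li with CeCl3 in THF at −78 °C gives the β-hydroxysilane F5, and syn-elimination with KH in THF (0 °C → rt) gives 4.

Further compounds
F1 | step 14 | (E)-{(4S)-4-[tert-butyl(dimethyl)silyl]oxy-2,6,6-trimethylcyclohex-2-en-1-ylidene}methyl trifluoromethanesulfonate | FC(F)(F)S(=O)(=O)O/C=C1/C(C)=C[C@@H](O[Si](C)(C)C(C)(C)C)CC1(C)C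
F2 | step 14 | C30 retro-polyenyl pinacol boronate (18 with Bpin in place of OTf) | CC1=CC2(OCCO2)CC(C)(C)\C1=C/C=C(C)/C=C/C=C(C)/C=C/C=C/C(C)=C/C=C/C(C)=C/B1OC(C)(C)C(C)(C)O1
F3 | step 13 | 3-oxo-8'-apo-ε-caroten-8'-al (racemic at C6, 7E/7Z) | CC1=CC(=O)CC(C)(C)C1C=C/C(C)=C/C=C/C(C)=C/C=C/C=C(C)/C=C/C=C(C)/C=O
F4 | step 13 | C30 retro-polyenyl triflate with free ring A dienone | CC1=CC(=O)CC(C)(C)\C1=C/C=C(C)/C=C/C=C(C)/C=C/C=C/C(C)=C/C=C/C(C)=C/OS(=O)(=O)C(F)(F)F
F5 | step 3 | (4S)-4-[tert-butyl(dimethyl)silyl]oxy-2,6,6-trimethyl-1-[(trimethylsilyl)methyl]cyclohex-2-en-1-ol (C1 epimers) | CC1=C[C@@H](O[Si](C)(C)C(C)(C)C)CC(C)(C)C1(O)C[Si](C)(C)C
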